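**Plan**

- Retrosynthesis: the two O–Si bonds and the C5–O–C6 epoxide go first. The ten-membered lactone is then cut at C6–C7 (alkenyl metal plus aldehyde). The open chain is cut at the C8 enoate ester, at the O9–C1 ester and at C5=C6 (iodo-olefination).
- Forward: the C1–C6 acid 9 is made from a C2-symmetric diene diol. It opens the C7–C14 epoxy alcohol 16 at C9, which joins the chain through the future ring oxygen. C8 is then acylated with enoic acid 14 and C7 is oxidised. The only ring closure is C6–C7; epoxidation and desilylation finish.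
- Stereochemistry: C3/C4 come from diol 1. C8 comes from Sharpless epoxidation (L-(+)-tartrate) and C9 from inversion in the epoxide opening. The side-chain center comes from (R)-2-methylbutanoic acid. C7 is set by Felkin–Anh addition anti to the C8–O bond, and C5/C6 by matched, hydroxyl-directed epoxidation (D-(−)-tartrate).
- Enabling feature: in the lactone ring (C1 carbonyl carbon to C9 plus the ring oxygen), C7 is a carbinol that is allylic to C5=C6 before epoxidation and anti to the acyloxy-bearing C8. An E-alkenyl metal at C6 adding to a C7 aldehyde produces exactly this pattern.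

Key step: step 15

Remark: the lactone is numbered C1 (carbonyl) to C9 (pentyl-bearing carbon), pentyl = C10–C14; (3R,4R)-hexa-1,5-diene-3,4-diol 1 and (R)-2-methylbutanoic acid 10 are assumed to be purchasable in enantiopure form. TBS = tert-butyldimethylsilyl, TES = triethylsilyl.

**Route**

Step 1
Reactants: 1 (3R,4R)-hexa-1,5-diene-3,4-diol
Product: 2 (3R,4R)-3,4-bis(TBS-oxy)hexa-1,5-diene
Conditions: TBSCl, imidazole, DMF, rt
Reagents that add atoms: tert-butyldimethylsilyl chloride, CC(C)(C)[Si](C)(C)Cl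
Why: Silyl ether formation on both secondary allylic hydroxyls installs fluoride-labile groups that should last to the final step, and no stereocenter is touched.

Step 2
Reactants: 2 (3R,4R)-3,4-bis(TBS-oxy)hexa-1,5-diene
Product: 4 (2S,3R)-2,3-bis(TBS-oxy)pent-4-enal, via ozonide 3 (not isolated)
Conditions: O3 (about 0.6 equiv, as a cold CH2Cl2 solution), CH2Cl2, −78 °C; then PPh3, −78 °C to rt; unreacted 2 recovered and recycled
Reagents that add atoms: ozone, [O-][O+]=O
Why: Ozonolysis with reductive work-up cleaves one of the two vinyl groups, which the C2 axis makes equivalent, so limiting ozone should give a single α-silyloxy aldehyde with both stereocenters untouched.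

Step 3
Reactants: 4 (2S,3R)-2,3-bis(TBS-oxy)pent-4-enal
Product: 5 (1E,3R,4R)-3,4-bis(TBS-oxy)-1-iodohexa-1,5-diene
Conditions: CrCl2, CHI3, THF/1,4-dioxane, 0 °C to rt
Reagents that add atoms: iodoform, IC(I)I
Why: Takai iodo-olefination, in which the geminal dichromium reagent from CHI3 adds to the aldehyde and eliminates to the E-iodoalkene (C5=C6), should leave the terminal alkene and the silyl ethers alone under the non-basic divalent chromium conditions.

Step 4
Reactants: 5 (1E,3R,4R)-3,4-bis(TBS-oxy)-1-iodohexa-1,5-diene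
Product: 7 (3R,4R,5E)-3,4-bis(TBS-oxy)-6-iodohex-5-en-1-ol, via B-alkyl-9-BBN adduct 6 (not isolated)
Conditions: 9-BBN, THF, 0 °C to rt; then aq NaOH, H2O2, 0 °C
Reagents that add atoms: hydrogen peroxide, OO
Why: Hydroboration–oxidation with 9-BBN places boron on the terminal carbon of the unhindered vinyl group far faster than on the electron-poor internal iodoalkene, and alkaline peroxide then replaces boron by hydroxyl without touching C3 or C4.

Step 5
Reactants: 7 (3R,4R,5E)-3,4-bis(TBS-oxy)-6-iodohex-5-en-1-ol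
Product: 9 (3R,4R,5E)-3,4-bis(TBS-oxy)-6-iodohex-5-enoic acid, via aldehyde 8 (not isolated)
Conditions: TEMPO (cat.), PhI(OAc)2, MeCN/H2O, rt
Reagents that add atoms: water, O
Why: Oxoammonium (TEMPO) oxidation with PhI(OAc)2 in aqueous acetonitrile takes the primary alcohol through the aldehyde hydrate to the acid under near-neutral conditions that should spare silyl ethers and the iodoalkene.

Step 6
Reactants: 10 (R)-2-methylbutanoic acid
Product: 11 (R)-2-methylbutan-1-ol
Conditions: LiAlH4, Et2O, 0 °C to rt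
Reagents that add atoms: none
Why: Hydride reduction of a carboxylic acid with LiAlH4 proceeds through the carboxylate, which is not enolised, so the α-center should be kept.

Step 7
Reactants: 11 (R)-2-methylbutan-1-ol
Product: 13 ethyl (2E,4R)-2,4-dimethylhex-2-enoate, via (R)-2-methylbutanal 12 (not isolated)
Conditions: TEMPO (cat.), PhI(OAc)2, CH2Cl2, rt; then Ph3P=C(CH3)CO2Et, rt
Reagents that add atoms: ethyl 2-(triphenylphosphoranylidene)propanoate, CCOC(=O)C(C)=P(c1ccccc1)(c1ccccc1)c1ccccc1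
Why: Oxoammonium oxidation followed in the same flask by Wittig olefination with a stabilised α-methyl ylide should give the E-trisubstituted enoate and avoids isolating the volatile, epimerisable aldehyde.

Step 8
Reactants: 13 ethyl (2E,4R)-2,4-dimethylhex-2-enoate
Product: 14 (2E,4R)-2,4-dimethylhex-2-enoic acid
Conditions: LiOH, THF/MeOH/H2O, rt; then aq HCl
Reagents that add atoms: lithium hydroxide, [Li+].[OH-]
Why: Saponification of the ethyl ester is expected to leave the E-alkene and the γ-center unchanged, since γ-deprotonation of the enoate does not compete at room temperature.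

Step 9
Reactants: 15 (E)-oct-2-en-1-ol
Product: 16 [(2S,3S)-3-pentyloxiran-2-yl]methanol
Conditions: Ti(OiPr)4 (cat.), L-(+)-diisopropyl tartrate (cat.), tert-butyl hydroperoxide, 4 Å molecular sieves, CH2Cl2, −20 °C
Reagents that add atoms: tert-butyl hydroperoxide, CC(C)(C)OO
Why: Sharpless asymmetric epoxidation with the titanium–L-(+)-tartrate complex delivers oxygen to the face of the E-allylic alcohol that gives the (2S,3S)-epoxide, which fixes the future C8 and, after inversion, C9.

Step 10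
Reactants: 16 [(2S,3S)-3-pentyloxiran-2-yl]methanol (slight excess); 9 (3R,4R,5E)-3,4-bis(TBS-oxy)-6-iodohex-5-enoic acid
Product: 17 (2S,3R)-1,2-dihydroxyoctan-3-yl ester of acid 9
Conditions: Ti(OiPr)4 (1.5 equiv), CH2Cl2, rt; aqueous tartaric acid work-up
Reagents that add atoms: none
Why: Titanium-mediated opening of a 2,3-epoxy alcohol by a carboxylic acid holds the epoxy alkoxide and the carboxylate on one titanium centre, so the acid oxygen should attack the distal carbon C3 with inversion, forming the O9–C1 ester and the 9R center together while C8 keeps its oxygen and configuration.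

Step 11
Reactants: 17 (2S,3R)-1,2-dihydroxyoctan-3-yl ester of acid 9
Product: 18 (2S,3R)-2-hydroxy-1-(TES-oxy)octan-3-yl ester of acid 9
Conditions: TESCl, imidazole, CH2Cl2, −78 to −20 °C
Reagents that add atoms: chlorotriethylsilane, CC[Si](Cl)(CC)CC
Why: Selective silylation is expected because the primary C7 hydroxyl reacts with TESCl at low temperature much faster than the flanked secondary C8 hydroxyl.

Step 12
Reactants: 18 (2S,3R)-2-hydroxy-1-(TES-oxy)octan-3-yl ester of acid 9; 14 (2E,4R)-2,4-dimethylhex-2-enoic acid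
Product: 20 (2S,3R)-2-[(2E,4R)-2,4-dimethylhex-2-enoyloxy]-1-(TES-oxy)octan-3-yl ester of acid 9, via mixed anhydride 19 (not isolated)
Conditions: 14, 2,4,6-trichlorobenzoyl chloride, Et3N, toluene, rt; then 18, DMAP, 0 °C to rt
Reagents that add atoms: none
Why: Yamaguchi esterification transfers the enoyl group from the mixed 2,4,6-trichlorobenzoic anhydride to the C8 hydroxyl under DMAP catalysis, and the quick, mild acylation should leave C8 and the γ-center of the enoate unchanged.

Step 13
Reactants: 20 (2S,3R)-2-[(2E,4R)-2,4-dimethylhex-2-enoyloxy]-1-(TES-oxy)octan-3-yl ester of acid 9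
Product: 21 (2S,3R)-2-[(2E,4R)-2,4-dimethylhex-2-enoyloxy]-1-hydroxyoctan-3-yl ester of acid 9
Conditions: PPTS (cat.), MeOH/CH2Cl2, 0 °C
Reagents that add atoms: none
Why: Acid-catalysed methanolysis of silyl ethers cleaves a primary triethylsilyl ether much faster than secondary tert-butyldimethylsilyl ethers, so only the C7 hydroxyl should be freed.

Step 14
Reactants: 21 (2S,3R)-2-[(2E,4R)-2,4-dimethylhex-2-enoyloxy]-1-hydroxyoctan-3-yl ester of acid 9
Product: 22 (2R,3R)-2-[(2E,4R)-2,4-dimethylhex-2-enoyloxy]-1-oxooctan-3-yl ester of acid 9 (C7 aldehyde, vinyl iodide at C6)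
Conditions: Dess–Martin periodinane, pyridine, CH2Cl2, 0 °C to rt; used directly
Reagents that add atoms: none
Why: Dess–Martin oxidation buffered with pyridine gives the aldehyde without strong base, which should avoid epimerisation at C8 and β-elimination of the C9 acyloxy group.

Step 15
Reactants: 22 (2R,3R)-2-[(2E,4R)-2,4-dimethylhex-2-enoyloxy]-1-oxooctan-3-yl (3R,4R,5E)-3,4-bis(TBS-oxy)-6-iodohex-5-enoate
Product: 23 (3R,4R,5E,7S,8S,9R)-3,4-bis(TBS-oxy)-8-[(2E,4R)-2,4-dimethylhex-2-enoyloxy]-7-hydroxytetradec-5-en-9-olide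
Conditions: CrCl2 (excess), NiCl2 (cat.), degassed DMSO, slow addition to about 0.003 M, rt
Reagents that add atoms: none
Why: Zerovalent nickel, formed from NiCl2 by divalent chromium, inserts into the C6–I bond with retention of the E geometry and passes the alkenyl group to trivalent chromium, and this alkenylchromium adds to the C7 aldehyde (Nozaki–Hiyama–Kishi reaction). The closest known reaction type is the intramolecular Nozaki–Hiyama–Kishi coupling used to close medium-ring lactones as allylic alcohols. The ten-membered ring closes in a 10-exo-trig mode by C6–C7 bond formation, and slow addition at high dilution should favour it over oligomerisation. The new C7 center is controlled by C8: in the polar Felkin–Anh arrangement the C8–O bond lies anti to the incoming alkenyl group, which should give the 7,8-anti (7S) carbinol. The step needs attack at the aldehyde only, which the aldehyde-selective, weakly basic alkenylchromium secures in the presence of both esters, and it needs the C8 acyl group to stay on O8, which the hindered α-methyl enoate and the poorly nucleophilic chromium alkoxide secure.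

Step 16
Reactants: 23 (3R,4R,5E,7S,8S,9R)-3,4-bis(TBS-oxy)-8-[(2E,4R)-2,4-dimethylhex-2-enoyloxy]-7-hydroxytetradec-5-en-9-olide
Product: 24 (3R,4R,5S,6R,7S,8S,9R)-3,4-bis(TBS-oxy)-8-[(2E,4R)-2,4-dimethylhex-2-enoyloxy]-5,6-epoxy-7-hydroxytetradecan-9-olide (C4/C5 descriptors differ from those of the target only because of the silyl groups)
Conditions: Ti(OiPr)4, D-(−)-diisopropyl tartrate, tert-butyl hydroperoxide, 4 Å molecular sieves, CH2Cl2, −20 °C
Reagents that add atoms: tert-butyl hydroperoxide, CC(C)(C)OO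
Why: Sharpless epoxidation of a secondary allylic alcohol in the matched sense is expected, since with D-(−)-tartrate the 7S carbinol is the fast-reacting configuration and oxygen goes to the C5=C6 face erythro to the C7 hydroxyl, while the silylated C4 oxygen cannot direct to the other face.

Step 17
Reactants: 24 (3R,4R,5S,6R,7S,8S,9R)-3,4-bis(TBS-oxy)-8-[(2E,4R)-2,4-dimethylhex-2-enoyloxy]-5,6-epoxy-7-hydroxytetradecan-9-olide
Product: 25 (3R,4S,5R,6R,7S,8S,9R)-8-[(2E,4R)-2,4-dimethylhex-2-enoyloxy]-5,6-epoxy-3,4,7-trihydroxytetradecan-9-olide (CNP0548321.2)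
Conditions: HF·pyridine, pyridine, THF, 0 °C to rt
Reagents that add atoms: none
Why: Fluoride-mediated desilylation with pyridine-buffered HF should remove both secondary silyl ethers without opening the epoxide or transposing the lactone.

**Compound list**

1 | (3R,4R)-hexa-1,5-diene-3,4-diol | C=C[C@@H](O)[C@H](O)C=C | starting material
2 | (3R,4R)-3,4-bis(tert-butyldimethylsilyloxy)hexa-1,5-diene | C=C[C@@H](O[Si](C)(C)C(C)(C)C)[C@H](O[Si](C)(C)C(C)(C)C)C=C | intermediate
3 | 3-[(1S,2R)-1,2-bis(tert-butyldimethylsilyloxy)but-3-enyl]-1,2,4-trioxolane (ozonide, trioxolane carbon unassigned) | C=C[C@@H](O[Si](C)(C)C(C)(C)C)[C@H](O[Si](C)(C)C(C)(C)C)C1OCOO1 | intermediate (not isolated)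
4 | (2S,3R)-2,3-bis(tert-butyldimethylsilyloxy)pent-4-enal | C=C[C@@H](O[Si](C)(C)C(C)(C)C)[C@H](O[Si](C)(C)C(C)(C)C)C=O | intermediate
5 | (1E,3R,4R)-3,4-bis(tert-butyldimethylsilyloxy)-1-iodohexa-1,5-diene | C=C[C@@H](O[Si](C)(C)C(C)(C)C)[C@H](O[Si](C)(C)C(C)(C)C)/C=C/I | intermediate
6 | 9-[(3R,4R,5E)-3,4-bis(tert-butyldimethylsilyloxy)-6-iodohex-5-enyl]-9-borabicyclo[3.3.1]nonane | B1(CC[C@@H](O[Si](C)(C)C(C)(C)C)[C@H](O[Si](C)(C)C(C)(C)C)/C=C/I)C2CCCC1CCC2 | intermediate (not isolated)
7 | (3R,4R,5E)-3,4-bis(tert-butyldimethylsilyloxy)-6-iodohex-5-en-1-ol | OCC[C@@H](O[Si](C)(C)C(C)(C)C)[C@H](O[Si](C)(C)C(C)(C)C)/C=C/I | intermediate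
8 | (3R,4R,5E)-3,4-bis(tert-butyldimethylsilyloxy)-6-iodohex-5-enal | O=CC[C@@H](O[Si](C)(C)C(C)(C)C)[C@H](O[Si](C)(C)C(C)(C)C)/C=C/I | intermediate (not isolated)
9 | (3R,4R,5E)-3,4-bis(tert-butyldimethylsilyloxy)-6-iodohex-5-enoic acid | OC(=O)C[C@@H](O[Si](C)(C)C(C)(C)C)[C@H](O[Si](C)(C)C(C)(C)C)/C=C/I | intermediate
10 | (R)-2-methylbutanoic acid | CC[C@@H](C)C(=O)O | starting material
11 | (R)-2-methylbutan-1-ol | CC[C@@H](C)CO | intermediate
12 | (R)-2-methylbutanal | CC[C@@H](C)C=O | intermediate (not isolated)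
13 | ethyl (2E,4R)-2,4-dimethylhex-2-enoate | CCOC(=O)/C(C)=C/[C@H](C)CC | intermediate
14 | (2E,4R)-2,4-dimethylhex-2-enoic acid | OC(=O)/C(C)=C/[C@H](C)CC | intermediate
15 | (E)-oct-2-en-1-ol | CCCCC/C=C/CO | starting material
16 | [(2S,3S)-3-pentyloxiran-2-yl]methanol | CCCCC[C@@H]1O[C@H]1CO | intermediate
17 | (2S,3R)-1,2-dihydroxyoctan-3-yl (3R,4R,5E)-3,4-bis(tert-butyldimethylsilyloxy)-6-iodohex-5-enoate | CCCCC[C@@H](OC(=O)C[C@@H](O[Si](C)(C)C(C)(C)C)[C@H](O[Si](C)(C)C(C)(C)C)/C=C/I)[C@@H](O)CO | intermediate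
18 | (2S,3R)-2-hydroxy-1-(triethylsilyloxy)octan-3-yl (3R,4R,5E)-3,4-bis(tert-butyldimethylsilyloxy)-6-iodohex-5-enoate | CCCCC[C@@H](OC(=O)C[C@@H](O[Si](C)(C)C(C)(C)C)[C@H](O[Si](C)(C)C(C)(C)C)/C=C/I)[C@@H](O)CO[Si](CC)(CC)CC | intermediate
19 | (2E,4R)-2,4-dimethylhex-2-enoic 2,4,6-trichlorobenzoic anhydride | O=C(OC(=O)/C(C)=C/[C@H](C)CC)c1c(Cl)cc(Cl)cc1Cl | intermediate (not isolated)
20 | (2S,3R)-2-[(2E,4R)-2,4-dimethylhex-2-enoyloxy]-1-(triethylsilyloxy)octan-3-yl (3R,4R,5E)-3,4-bis(tert-butyldimethylsilyloxy)-6-iodohex-5-enoate | CCCCC[C@@H](OC(=O)C[C@@H](O[Si](C)(C)C(C)(C)C)[C@H](O[Si](C)(C)C(C)(C)C)/C=C/I)[C@@H](OC(=O)/C(C)=C/[C@H](C)CC)CO[Si](CC)(CC)CC | intermediate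
21 | (2S,3R)-2-[(2E,4R)-2,4-dimethylhex-2-enoyloxy]-1-hydroxyoctan-3-yl (3R,4R,5E)-3,4-bis(tert-butyldimethylsilyloxy)-6-iodohex-5-enoate | CCCCC[C@@H](OC(=O)C[C@@H](O[Si](C)(C)C(C)(C)C)[C@H](O[Si](C)(C)C(C)(C)C)/C=C/I)[C@@H](OC(=O)/C(C)=C/[C@H](C)CC)CO | intermediate
22 | (2R,3R)-2-[(2E,4R)-2,4-dimethylhex-2-enoyloxy]-1-oxooctan-3-yl (3R,4R,5E)-3,4-bis(tert-butyldimethylsilyloxy)-6-iodohex-5-enoate | CCCCC[C@@H](OC(=O)C[C@@H](O[Si](C)(C)C(C)(C)C)[C@H](O[Si](C)(C)C(C)(C)C)/C=C/I)[C@@H](OC(=O)/C(C)=C/[C@H](C)CC)C=O | intermediate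
23 | (3R,4R,5E,7S,8S,9R)-3,4-bis(tert-butyldimethylsilyloxy)-8-[(2E,4R)-2,4-dimethylhex-2-enoyloxy]-7-hydroxytetradec-5-en-9-olide | CCCCC[C@H]1OC(=O)C[C@@H](O[Si](C)(C)C(C)(C)C)[C@H](O[Si](C)(C)C(C)(C)C)/C=C/[C@H](O)[C@@H]1OC(=O)/C(C)=C/[C@H](C)CC | intermediate
24 | (3R,4R,5S,6R,7S,8S,9R)-3,4-bis(tert-butyldimethylsilyloxy)-8-[(2E,4R)-2,4-dimethylhex-2-enoyloxy]-5,6-epoxy-7-hydroxytetradecan-9-olide | CCCCC[C@H]1OC(=O)C[C@@H](O[Si](C)(C)C(C)(C)C)[C@H](O[Si](C)(C)C(C)(C)C)[C@H]2O[C@@H]2[C@H](O)[C@@H]1OC(=O)/C(C)=C/[C@H](C)CC | intermediate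
25 | (3R,4S,5R,6R,7S,8S,9R)-8-[(2E,4R)-2,4-dimethylhex-2-enoyloxy]-5,6-epoxy-3,4,7-trihydroxytetradecan-9-olide | CCCCC[C@H]1OC(=O)C[C@@H](O)[C@H](O)[C@H]2O[C@@H]2[C@H](O)[C@@H]1OC(=O)/C(C)=C/[C@H](C)CC | target

**Summary**

Total step count: 17. Longest linear sequence: 13 steps (steps 1–5, then 10–17).

Steps most likely to fail:

Step 15. The alkenylchromium may add to the wrong face of the C7 aldehyde, because strain in the closing ten-membered transition state can override the Felkin–Anh preference, and intermolecular coupling may compete. The fallback sets the C7 center after ring closure by reagent control. It sets out from 23 as obtained (mixed with its C7 epimer). Dess–Martin oxidation in CH2Cl2 with pyridine would convert both epimers into the single enone (3R,4R,5E,8R,9R)-3,4-bis(tert-butyldimethylsilyloxy)-8-[(2E,4R)-2,4-dimethylhex-2-enoyloxy]-7-oxotetradec-5-en-9-olide F5. Corey–Bakshi–Shibata reduction with (S)-1-methyl-3,3-diphenyltetrahydro-1H,3H-pyrrolo[1,2-c][1,3,2]oxazaborole and BH3·SMe2 at low temperature, with the alkenyl arm acting as the larger group, should then deliver hydride to the face that gives the 7S carbinol. The sequence comes back to the route at 23.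

Step 16. Oxygen transfer may be slow or poorly face-selective, because the hindered macrocyclic carbinol binds weakly to the titanium–tartrate complex, and titanium may also promote acyl transfer from O8 to O7. The fallback replaces hydroxyl direction by a reagent-controlled, non-directed epoxidation. It sets out from 23. Silylation with TESOTf and 2,6-lutidine would give (3R,4R,5E,7S,8R,9R)-3,4-bis(tert-butyldimethylsilyloxy)-8-[(2E,4R)-2,4-dimethylhex-2-enoyloxy]-7-(triethylsilyloxy)tetradec-5-en-9-olide F6. Shi epoxidation with the D-fructose-derived ketone 1,2:4,5-di-O-isopropylidene-β-D-erythro-2,3-hexodiulo-2,6-pyranose, Oxone (KHSO5) and K2CO3 buffer in MeCN/dimethoxymethane/water at 0 °C should place oxygen on the same C5=C6 face as in 24. This gives the C7 triethylsilyl ether of 24, 3,4-bis(tert-butyldimethylsilyloxy)-8-[(2E,4R)-2,4-dimethylhex-2-enoyloxy]-5,6-epoxy-7-(triethylsilyloxy)tetradecan-9-olide F7. HF·pyridine in THF/pyridine would then remove all three silyl groups, so the sequence comes back to the route at 25.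

Step 10. The carboxylate may attack C2 of the epoxide instead of C3, or the new acyl group may drift from O9 to O8 or O7 in the titanium-bound diol, either of which would consume the valuable acid 9. The fallback makes the C9–O bond with a cheap acid and attaches 9 by ordinary esterification. It sets out from 16. Opening with benzoic acid and Ti(OiPr)4 would give (2S,3R)-1,2-dihydroxyoctan-3-yl benzoate F1, from which any regioisomer is removed. 2,2-Dimethoxypropane with PPTS ties up the diol as (1R)-1-[(4S)-2,2-dimethyl-1,3-dioxolan-4-yl]hexyl benzoate F2. K2CO3 in methanol frees the C9 hydroxyl as (1R)-1-[(4S)-2,2-dimethyl-1,3-dioxolan-4-yl]hexan-1-ol F3. Yamaguchi esterification with 9 gives (1R)-1-[(4S)-2,2-dimethyl-1,3-dioxolan-4-yl]hexyl (3R,4R,5E)-3,4-bis(tert-butyldimethylsilyloxy)-6-iodohex-5-enoate F4. CuCl2·2H2O in acetonitrile at 0 °C should cleave the terminal acetonide without loss of the silyl ethers, so the sequence comes back to the route at 17.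

**Further compounds**

F1 | step 10 | (2S,3R)-1,2-dihydroxyoctan-3-yl benzoate | CCCCC[C@@H](OC(=O)c1ccccc1)[C@@H](O)CO
F2 | step 10 | (1R)-1-[(4S)-2,2-dimethyl-1,3-dioxolan-4-yl]hexyl benzoate | CCCCC[C@@H](OC(=O)c1ccccc1)[C@@H]1COC(C)(C)O1
F3 | step 10 | (1R)-1-[(4S)-2,2-dimethyl-1,3-dioxolan-4-yl]hexan-1-ol | CCCCC[C@@H](O)[C@@H]1COC(C)(C)O1
F4 | step 10 | (1R)-1-[(4S)-2,2-dimethyl-1,3-dioxolan-4-yl]hexyl (3R,4R,5E)-3,4-bis(tert-butyldimethylsilyloxy)-6-iodohex-5-enoate | CCCCC[C@@H](OC(=O)C[C@@H](O[Si](C)(C)C(C)(C)C)[C@H](O[Si](C)(C)C(C)(C)C)/C=C/I)[C@@H]1COC(C)(C)O1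
F5 | step 15 | (3R,4R,5E,8R,9R)-3,4-bis(tert-butyldimethylsilyloxy)-8-[(2E,4R)-2,4-dimethylhex-2-enoyloxy]-7-oxotetradec-5-en-9-olide | CCCCC[C@H]1OC(=O)C[C@@H](O[Si](C)(C)C(C)(C)C)[C@H](O[Si](C)(C)C(C)(C)C)/C=C/C(=O)[C@@H]1OC(=O)/C(C)=C/[C@H](C)CC
F6 | step 16 | (3R,4R,5E,7S,8R,9R)-3,4-bis(tert-butyldimethylsilyloxy)-8-[(2E,4R)-2,4-dimethylhex-2-enoyloxy]-7-(triethylsilyloxy)tetradec-5-en-9-olide | CCCCC[C@H]1OC(=O)C[C@@H](O[Si](C)(C)C(C)(C)C)[C@H](O[Si](C)(C)C(C)(C)C)/C=C/[C@H](O[Si](CC)(CC)CC)[C@@H]1OC(=O)/C(C)=C/[C@H](C)CC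
F7 | step 16 | 3,4-bis(tert-butyldimethylsilyloxy)-8-[(2E,4R)-2,4-dimethylhex-2-enoyloxy]-5,6-epoxy-7-(triethylsilyloxy)tetradecan-9-olide, configured as 24 | CCCCC[C@H]1OC(=O)C[C@@H](O[Si](C)(C)C(C)(C)C)[C@H](O[Si](C)(C)C(C)(C)C)[C@H]2O[C@@H]2[C@H](O[Si](CC)(CC)CC)[C@@H]1OC(=O)/C(C)=C/[C@H](C)CC
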